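## The problem

The target is a 2,3-dihydrobenzofuran (benzene ring A fused to dihydrofuran ring B) with three oxygenated appendages: a 1-formylvinyl group on C2, an isovalerate on C3, and an (S)-1-(senecioyloxy)ethyl group on C5, para to O1. C2 and C3 are contiguous, both R and cis, so they must be made together or taken together from one source. The benzylic carbinol on C5 is too far from them to be steered by the ring and needs reagent control. The C3 oxygen is benzylic and β to C2–H, and its expulsion aromatises ring B to a benzofuran. This becomes easy once a side-chain carbonyl acidifies C2–H or once C3–O is acylated, which dictates when the aldehyde and the esters may appear. The enal is a Michael acceptor and, next to a free cis C3–OH, would close to a lactol. The p-alkoxybenzylic senecioate can ionise under acid and can deconjugate under base, and two different acyl groups must reach two secondary hydroxyls without crossover. The enabling feature is that O1, C2, C3, C3a and C7a, with the cis C2/C3 pair and a C2 branch carrying one more oxygenated carbon, are the ring oxygen, C4, C3, C2, C1 and C5/C6 of a D-arabino hexofuranoid glycal. Only C4–C7 of ring A are missing, and these are the two carbons of a vinyl ether plus the two of an ynone.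

## Retrosynthesis

**Aldehyde last (22 ⇐ 21 ⇐ 20).** The enal of 22 is traced to allylic alcohol 21 and this to its PMB ether 20. Unveiling the aldehyde last means no enolisable or electrophilic carbonyl sits next to C2 while C3 carries an ester, and no free C3–OH ever faces the aldehyde. The forward steps need only a neutral ether cleavage and a neutral allylic oxidation.

**C3 ester (20 ⇐ 19 ⇐ 18).** The isovalerate is cut at its acyl–O bond to alcohol 19, which comes from silyl ether 18. A silyl ether at C3 is a far poorer leaving group than an ester and is therefore kept through all steps in which the side chain is a ketone. Fluoride must remove it without touching the C6 protecting group, which is why that group is PMB.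

**C2 side chain (18 ⇐ 17 ⇐ 16 ⇐ 14 ⇐ 13).** The C=CH2 bond is cut to ketone 17, the ketone to carbinol 16, and 16 through stannylene acetal 15 to diol 14, which is the hydrolysed dioxolane of 13. This uses sugar C5 as the alkene carbon and sugar C6 as the future aldehyde carbon, so no late allylic C–H oxidation is needed. The alternative of carrying the methylene group through the glycal stage was rejected because an allylic silyl ether and its allylic, α-oxygenated C–H would not survive the t-BuLi needed at C1. The price is ketone 17, which demands a non-basic methylenation.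

**C5 side chain (13 ⇐ 12 ⇐ 11).** The senecioate is cut at the acyl–O bond to carbinol 12 and the carbinol C–H bond to aryl methyl ketone 11. Doing this before the side-chain work removes the only other ketone before 17 is made, and the senecioate then serves as its own protecting group. The reduction must be catalyst-controlled.

**Ring A (11 ⇐ 8 + 9, through 10).** The C3a–C4 and C5–C6 bonds are cut, which reduces the arene to diene 8 and but-3-yn-2-one 9. Against cuts inside ring B (C2–C3, C3–C3a or O1–C2), this leaves both stereocentres untouched in a sugar and makes the acetyl position a matter of diene polarisation, not of arene substitution. The forward reaction must be regioselective and must aromatise by loss of ethanol from cycloadduct 10, not by loss of the C3 oxygen.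

**Diene (8 ⇐ 6 + 7).** The bond between glycal C1 and the vinyl carbon is cut to 1-iodoglycal 6 and the commercial E-boronate 7. A cross-coupling fixes the E geometry that the cycloaddition needs. Olefination of a 1-formyl glycal would give E/Z mixtures.

**Glycal (6 ⇐ 4 ⇐ 3 ⇐ 2 ⇐ 1).** Iodide 6 comes from C1 lithiation of silyl glycal 4 (through lithio species 5), 4 from alcohol 3, and 3 by reductive fragmentation of chloride 2, made from diacetone-D-mannose 1. Sugar C2 ends as the sp2 carbon C3a, so mannose and glucose give the same glycal. Mannose is preferred because its 2,3-cis acetonide delivers the glycal with a free 3-OH in two steps, and the 5,6-acetonide left in place is inert to t-BuLi. TIPS is chosen over a benzylic ether at O3 because it has no acidic C–H.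

## Roads not taken

Alternative 1: The cut is the C2–C3 bond. An eight-membered cyclic aryl enol ether A2 already holds O1 on the future C2 and the future C3 as a benzylic OCH2 of an allylic ether. Deprotonation there with t-BuLi and a chiral bis(oxazoline) would trigger a transannular [2,3]-Wittig shift that forms C2–C3, frees the C3 alkoxide and turns the enol ether into the 2-propenyl group, giving alcohol A1. Its merits are real: ring B, both stereocentres and the propenyl group arise in one step from an achiral, quickly made precursor, and the route would probably be several steps shorter than the chosen one. Its weak points are that absolute configuration rests on a ligand-controlled organolithium rearrangement whose selectivity is substrate-dependent and untested in a medium ring, and that [1,2]-shift and lithiation at other sites compete. The side-chain methyl would also have to be oxidised to the aldehyde late, next to C2–H and two sensitive esters. Any shortfall in enantiopurity turns into diastereomers after the second asymmetric step. Against the shorter count, the chosen plan sets C2/C3 configuration taken intact from a sugar and a side-chain oxygen that is already in place.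

Alternative 2: The cut is the C3–C3a bond. A trans 4-aryloxy-5-menthyloxy lactone A4, made by conjugate addition of the acetyl-bearing phenol to a menthol-derived butenolide acetal, would be ionised by a Lewis acid. The oxocarbenium carbon would then be attacked by the ortho carbon of the aryl ether, closing ring B as the cis-fused tricyclic lactone A3. The chirality source is cheaper than any sugar sequence, the cis fusion is enforced by the 5/5 ring system, and the core is reached in very few steps. The weak points are a Friedel–Crafts attack by an arene deactivated through its para acetyl group, and a cation β to the aryloxy oxygen that can lose phenoxide instead. The lactone must afterwards be α-methylenated and reduced to the aldehyde level, and the resulting cis 3-hydroxy enal would sit as a cyclic lactol, which makes selective isovalerylation of C3–OH awkward. The chosen plan is longer but builds ring A instead of substituting it, and keeps C3–O silylated until the aldehyde is the last thing to appear.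

Alternative 3: The cut is the O1–C2 bond, re-formed by migration. A cis 4-acyloxy-2,2-dimethylchroman-3-ol A6, available by catalytic asymmetric dihydroxylation of the corresponding chromene and acylation of the benzylic hydroxyl, would be triflated at C3–OH. The ring oxygen would shift from the quaternary carbon to C3, and the tertiary cation would lose a methyl proton, giving the ring-contracted ester A5 with the isovalerate already installed. This is probably the shortest road of all and uses one of the most reliable asymmetric oxidations. Its weak points are mechanistic: the C4–H is anti to the leaving group and can migrate instead of the ring oxygen, and elimination to an enol ester competes. The product also still lacks the side-chain oxygen, so an allylic oxidation of the propenyl methyl must be done late on a compound that eliminates easily to a benzofuran. The chosen plan concedes step count and catalytic economy and sets against them the absence of a cationic skeletal rearrangement and a side-chain oxygen supplied by the sugar.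

Key step: step 6

## Route

Remark: sugar C2 becomes the sp2 carbon C3a, so D-mannose (same C3, C4 and C5 as D-glucose) is used as the source of the D-arabino glycal.

Step 1
Reactants: 1 2,3:5,6-di-O-isopropylidene-α-D-mannofuranose
Product: 2 2,3:5,6-di-O-isopropylidene-α-D-mannofuranosyl chloride
Conditions: PPh3, CCl4, THF, reflux
Reagents that add atoms: carbon tetrachloride, ClC(Cl)(Cl)Cl
Why: Appel-type chlorination of the lactol hydroxyl; the anomeric configuration does not matter because C1 becomes sp2 in step 2.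

Step 2
Reactants: 2 2,3:5,6-di-O-isopropylidene-α-D-mannofuranosyl chloride
Product: 3 1,4-anhydro-2-deoxy-5,6-O-isopropylidene-D-arabino-hex-1-enitol
Conditions: Li, liquid NH3, THF, −78 °C; then NH4Cl
Reagents that add atoms: none
Why: Two-electron reduction of the C–Cl bond gives an anomeric carbanion that expels the C2 oxygen of the 2,3-acetonide (reductive β-elimination, the classical dissolving-metal route to furanoid glycals); the hemiketal alkoxide sheds acetone and leaves the free 3-OH, with C3, C4 and C5 untouched.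

Step 3
Reactants: 3 1,4-anhydro-2-deoxy-5,6-O-isopropylidene-D-arabino-hex-1-enitol
Product: 4 1,4-anhydro-2-deoxy-5,6-O-isopropylidene-3-O-triisopropylsilyl-D-arabino-hex-1-enitol
Conditions: TIPSCl, imidazole, DMF, 23 °C
Reagents that add atoms: triisopropylsilyl chloride, CC(C)[Si](Cl)(C(C)C)C(C)C
Why: Silylation of the allylic secondary alcohol under basic conditions that the acid-labile enol ether tolerates; TIPS withstands t-BuLi and has no benzylic or allylic C–H.

Step 4
Reactants: 4 1,4-anhydro-2-deoxy-5,6-O-isopropylidene-3-O-triisopropylsilyl-D-arabino-hex-1-enitol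
Product: 6 1,4-anhydro-2-deoxy-1-iodo-5,6-O-isopropylidene-3-O-triisopropylsilyl-D-arabino-hex-1-enitol, via 1-lithio glycal 5 (not isolated)
Conditions: t-BuLi, THF, −78 → 0 °C; then I2, THF, −78 °C
Reagents that add atoms: iodine, II
Why: The vinylic C1–H next to the ring oxygen is the kinetically most acidic site, and α-lithiation of silyl-protected glycals with t-BuLi is established, also for 3-O-silyl furanoid glycals; iodine quench of the alkenyllithium gives the α-iodo enol ether, which is used at once.

Step 5
Reactants: 6 1,4-anhydro-2-deoxy-1-iodo-5,6-O-isopropylidene-3-O-triisopropylsilyl-D-arabino-hex-1-enitol; 7 (E)-2-(2-ethoxyethenyl)-4,4,5,5-tetramethyl-1,3,2-dioxaborolane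
Product: 8 1,4-anhydro-2-deoxy-1-C-[(E)-2-ethoxyethenyl]-5,6-O-isopropylidene-3-O-triisopropylsilyl-D-arabino-hex-1-enitol
Conditions: Pd(PPh3)4 (5 mol%), aq. K3PO4, THF, 45 °C
Reagents that add atoms: none
Why: Suzuki–Miyaura coupling of an alkenyl iodide with an alkenyl boronate under zerovalent palladium catalysis; both partners couple with retention, so the E geometry of 7 is carried into the diene, and the basic medium preserves both enol ethers.

Step 6
Reactants: 8 1,4-anhydro-2-deoxy-1-C-[(E)-2-ethoxyethenyl]-5,6-O-isopropylidene-3-O-triisopropylsilyl-D-arabino-hex-1-enitol; 9 but-3-yn-2-one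
Product: 11 1-[(2R,3R)-2-[(4R)-2,2-dimethyl-1,3-dioxolan-4-yl]-3-[(triisopropylsilyl)oxy]-2,3-dihydro-1-benzofuran-5-yl]ethan-1-one, via cycloadduct 10 (not isolated)
Conditions: toluene, 70 °C; then PPTS (cat.), 23 °C
Reagents that add atoms: none
Why: The glycal enol ether (C3a=C7a) and the E-ethoxyvinyl group form an s-cis 1-ethoxy-3-oxy-diene whose HOMO is raised by both oxygens and is largest at the glycal CH; it adds to the ynone in a concerted, asynchronous [4+2] in which C3a bonds to the alkyne CH (C4) and the ethoxy-bearing carbon (C6) bonds to the acetyl-bearing carbon (C5), giving 10. Ring A thus closes as a six-membered carbocycle by intermolecular [4+2] cycloaddition (four diene carbons plus two alkyne carbons), and 1,4-elimination of ethanol (ionisation of the doubly allylic, O1-stabilised C6–OEt bond, then loss of H-3a) aromatises it without an oxidant. The closest known reaction types are the benzannulation of 1-alkoxy-3-silyloxy-dienes with acetylenic ketones followed by loss of alcohol, and Diels–Alder reactions of C1-vinyl glycals. No lasting stereocentre is formed (C3a and C6 of 10 are erased), and C2 and C3 keep the sugar configuration as spectators. The step needs regioselectivity, secured because both donors (O1 on C7a, OEt on C6) polarise the diene the same way and place the acetyl group para to O1. It also needs loss of ethanol in preference to silanol, secured because C6–OEt is a vinylogous acetal whereas C3–O ionisation is unconjugated (C3a is sp3 in 10) and disfavoured by O1 on the neighbouring C2. The E geometry set in step 5 is what makes the s-cis conformer accessible.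

Step 7
Reactants: 11 1-[(2R,3R)-2-[(4R)-2,2-dimethyl-1,3-dioxolan-4-yl]-3-[(triisopropylsilyl)oxy]-2,3-dihydro-1-benzofuran-5-yl]ethan-1-one
Product: 12 (1S)-1-[(2R,3R)-2-[(4R)-2,2-dimethyl-1,3-dioxolan-4-yl]-3-[(triisopropylsilyl)oxy]-2,3-dihydro-1-benzofuran-5-yl]ethan-1-ol
Conditions: RuCl(p-cymene)[(S,S)-TsDPEN] (2 mol%), HCO2H/Et3N (5:2), DMF, 30 °C
Reagents that add atoms: none
Why: Noyori asymmetric transfer hydrogenation of an aryl methyl ketone; the (S,S)-TsDPEN catalyst delivers hydride to the Re face and sets the (S)-carbinol under catalyst control, the ring stereocentres being too remote to interfere; acetonide and silyl ether tolerate the formic acid/triethylamine medium.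

Step 8
Reactants: 12 (1S)-1-[(2R,3R)-2-[(4R)-2,2-dimethyl-1,3-dioxolan-4-yl]-3-[(triisopropylsilyl)oxy]-2,3-dihydro-1-benzofuran-5-yl]ethan-1-ol
Product: 13 (1S)-1-[(2R,3R)-2-[(4R)-2,2-dimethyl-1,3-dioxolan-4-yl]-3-[(triisopropylsilyl)oxy]-2,3-dihydro-1-benzofuran-5-yl]ethyl 3-methylbut-2-enoate
Conditions: 3-methylbut-2-enoic acid, DCC, DMAP (cat.), CH2Cl2, 0 → 23 °C
Reagents that add atoms: 3-methylbut-2-enoic acid, CC(C)=CC(O)=O
Why: Steglich esterification acylates the carbinol oxygen without breaking its C–O bond, so the S configuration is retained; the acid/carbodiimide protocol is preferred to the acid chloride/amine route, which tends to deconjugate senecioates through a vinylketene.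

Step 9
Reactants: 13 (1S)-1-[(2R,3R)-2-[(4R)-2,2-dimethyl-1,3-dioxolan-4-yl]-3-[(triisopropylsilyl)oxy]-2,3-dihydro-1-benzofuran-5-yl]ethyl 3-methylbut-2-enoate
Product: 14 (1S)-1-[(2R,3R)-2-[(1R)-1,2-dihydroxyethyl]-3-[(triisopropylsilyl)oxy]-2,3-dihydro-1-benzofuran-5-yl]ethyl 3-methylbut-2-enoate
Conditions: AcOH/H2O (4:1), 35 °C
Reagents that add atoms: none
Why: Acid-catalysed hydrolysis of the terminal isopropylidene acetal; the hindered secondary TIPS ether and both ester types should survive the weak acid, and the low temperature limits ionisation of the benzylic ester.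

Step 10
Reactants: 14 (1S)-1-[(2R,3R)-2-[(1R)-1,2-dihydroxyethyl]-3-[(triisopropylsilyl)oxy]-2,3-dihydro-1-benzofuran-5-yl]ethyl 3-methylbut-2-enoate
Product: 16 (1S)-1-[(2R,3R)-2-[(1R)-1-hydroxy-2-[(4-methoxybenzyl)oxy]ethyl]-3-[(triisopropylsilyl)oxy]-2,3-dihydro-1-benzofuran-5-yl]ethyl 3-methylbut-2-enoate, via stannylene acetal 15 (not isolated)
Conditions: Bu2SnO, toluene, reflux (Dean–Stark); then PMBCl, Bu4NI (cat.), 70 °C
Reagents that add atoms: 4-methoxybenzyl chloride, COc1ccc(CCl)cc1
Why: Stannylene-acetal-mediated regioselective O-alkylation of a terminal 1,2-diol: the primary oxygen of the five-membered stannylene is the more nucleophilic and takes the PMB group under neutral conditions that spare esters and silyl ether; PMB is chosen because it must outlive the fluoride of step 13.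

Step 11
Reactants: 16 (1S)-1-[(2R,3R)-2-[(1R)-1-hydroxy-2-[(4-methoxybenzyl)oxy]ethyl]-3-[(triisopropylsilyl)oxy]-2,3-dihydro-1-benzofuran-5-yl]ethyl 3-methylbut-2-enoate
Product: 17 (1S)-1-[(2S,3R)-2-{[(4-methoxybenzyl)oxy]acetyl}-3-[(triisopropylsilyl)oxy]-2,3-dihydro-1-benzofuran-5-yl]ethyl 3-methylbut-2-enoate (cis; the 2S label reflects a changed CIP priority and not an inversion)
Conditions: Dess–Martin periodinane, NaHCO3, CH2Cl2, 0 → 23 °C
Reagents that add atoms: none
Why: Dess–Martin oxidation of the secondary carbinol under bicarbonate buffer; the α-aryloxy ketone is enolisable and is taken on crude without chromatography.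

Step 12
Reactants: 17 (1S)-1-[(2S,3R)-2-{[(4-methoxybenzyl)oxy]acetyl}-3-[(triisopropylsilyl)oxy]-2,3-dihydro-1-benzofuran-5-yl]ethyl 3-methylbut-2-enoate
Product: 18 (1S)-1-[(2R,3R)-2-{3-[(4-methoxybenzyl)oxy]prop-1-en-2-yl}-3-[(triisopropylsilyl)oxy]-2,3-dihydro-1-benzofuran-5-yl]ethyl 3-methylbut-2-enoate
Conditions: Zn, CH2Br2, TiCl4, THF/CH2Cl2, 0 → 23 °C
Reagents that add atoms: dibromomethane, BrCBr
Why: Takai–Lombardo methylenation (gem-dimetallic CH2 reagent from Zn, CH2Br2 and TiCl4) converts the ketone into the 1,1-disubstituted alkene without a basic ylide, so C2 is not epimerised and the 3-silyloxy group is not expelled; esters, PMB ether and silyl ether are inert to the reagent.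

Step 13
Reactants: 18 (1S)-1-[(2R,3R)-2-{3-[(4-methoxybenzyl)oxy]prop-1-en-2-yl}-3-[(triisopropylsilyl)oxy]-2,3-dihydro-1-benzofuran-5-yl]ethyl 3-methylbut-2-enoate
Product: 19 (1S)-1-[(2R,3R)-3-hydroxy-2-{3-[(4-methoxybenzyl)oxy]prop-1-en-2-yl}-2,3-dihydro-1-benzofuran-5-yl]ethyl 3-methylbut-2-enoate
Conditions: TBAF, AcOH, THF, 0 → 23 °C
Reagents that add atoms: none
Why: Fluoride cleavage of the silyl ether, buffered with acetic acid so that the alkoxide neither attacks nor deconjugates the senecioate; the PMB ether is unaffected and no carbonyl acidifies C2–H at this stage.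

Step 14
Reactants: 19 (1S)-1-[(2R,3R)-3-hydroxy-2-{3-[(4-methoxybenzyl)oxy]prop-1-en-2-yl}-2,3-dihydro-1-benzofuran-5-yl]ethyl 3-methylbut-2-enoate
Product: 20 (2R,3R)-2-{3-[(4-methoxybenzyl)oxy]prop-1-en-2-yl}-5-[(1S)-1-[(3-methylbut-2-enoyl)oxy]ethyl]-2,3-dihydro-1-benzofuran-3-yl 3-methylbutanoate
Conditions: 3-methylbutanoyl chloride, pyridine, DMAP (cat.), CH2Cl2, 0 → 23 °C
Reagents that add atoms: 3-methylbutanoyl chloride, CC(C)CC(Cl)=O
Why: DMAP-catalysed acylation of the benzylic secondary alcohol with the saturated acid chloride; the C3–O bond is not broken, so the configuration is kept.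

Step 15
Reactants: 20 (2R,3R)-2-{3-[(4-methoxybenzyl)oxy]prop-1-en-2-yl}-5-[(1S)-1-[(3-methylbut-2-enoyl)oxy]ethyl]-2,3-dihydro-1-benzofuran-3-yl 3-methylbutanoate
Product: 21 (2R,3R)-2-(3-hydroxyprop-1-en-2-yl)-5-[(1S)-1-[(3-methylbut-2-enoyl)oxy]ethyl]-2,3-dihydro-1-benzofuran-3-yl 3-methylbutanoate
Conditions: DDQ, CH2Cl2/pH 7 buffer, 0 → 23 °C
Reagents that add atoms: none
Why: Oxidative PMB ether cleavage by DDQ (oxidation of the anisyl ring, hydrolysis of the resulting oxocarbenium ion); benzylic positions bearing acyloxy groups are poor hydride donors and should be left alone.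

Step 16
Reactants: 21 (2R,3R)-2-(3-hydroxyprop-1-en-2-yl)-5-[(1S)-1-[(3-methylbut-2-enoyl)oxy]ethyl]-2,3-dihydro-1-benzofuran-3-yl 3-methylbutanoate
Product: 22 (2R,3R)-5-[(1S)-1-[(3-methylbut-2-enoyl)oxy]ethyl]-2-(3-oxoprop-1-en-2-yl)-2,3-dihydro-1-benzofuran-3-yl 3-methylbutanoate
Conditions: MnO2, CH2Cl2, 23 °C
Reagents that add atoms: none
Why: MnO2 oxidises the primary allylic alcohol selectively to the 2-substituted acrolein under neutral heterogeneous conditions, so the enal appears only in the last step and neither ester nor C2/C3 is disturbed.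

## Compound list

1 | 2,3:5,6-di-O-isopropylidene-α-D-mannofuranose | CC1(C)OC[C@@H](O1)[C@H]1O[C@H](O)[C@H]2OC(C)(C)O[C@@H]12 | starting material
2 | 2,3:5,6-di-O-isopropylidene-α-D-mannofuranosyl chloride | CC1(C)OC[C@@H](O1)[C@H]1O[C@H](Cl)[C@H]2OC(C)(C)O[C@@H]12 | intermediate
3 | 1,4-anhydro-2-deoxy-5,6-O-isopropylidene-D-arabino-hex-1-enitol | CC1(C)OC[C@@H](O1)[C@H]1OC=C[C@H]1O | intermediate
4 | 1,4-anhydro-2-deoxy-5,6-O-isopropylidene-3-O-triisopropylsilyl-D-arabino-hex-1-enitol | CC1(C)OC[C@@H](O1)[C@H]1OC=C[C@H]1O[Si](C(C)C)(C(C)C)C(C)C | intermediate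
5 | 1,4-anhydro-2-deoxy-5,6-O-isopropylidene-1-lithio-3-O-triisopropylsilyl-D-arabino-hex-1-enitol (1-lithio glycal) | CC1(C)OC[C@@H](O1)[C@H]1OC([Li])=C[C@H]1O[Si](C(C)C)(C(C)C)C(C)C | intermediate
6 | 1,4-anhydro-2-deoxy-1-iodo-5,6-O-isopropylidene-3-O-triisopropylsilyl-D-arabino-hex-1-enitol | CC1(C)OC[C@@H](O1)[C@H]1OC(I)=C[C@H]1O[Si](C(C)C)(C(C)C)C(C)C | intermediate
7 | (E)-2-(2-ethoxyethenyl)-4,4,5,5-tetramethyl-1,3,2-dioxaborolane | CCO/C=C/B1OC(C)(C)C(C)(C)O1 | starting material
8 | 1,4-anhydro-2-deoxy-1-C-[(E)-2-ethoxyethenyl]-5,6-O-isopropylidene-3-O-triisopropylsilyl-D-arabino-hex-1-enitol | CC1(C)OC[C@@H](O1)[C@H]1OC(/C=C/OCC)=C[C@H]1O[Si](C(C)C)(C(C)C)C(C)C | intermediate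
9 | but-3-yn-2-one | CC(=O)C#C | starting material
10 | 1-[(2R,3R)-2-[(4R)-2,2-dimethyl-1,3-dioxolan-4-yl]-6-ethoxy-3-[(triisopropylsilyl)oxy]-2,3,3a,6-tetrahydro-1-benzofuran-5-yl]ethan-1-one (cycloadduct; C3a and C6 as formed) | CC1(C)OC[C@@H](O1)[C@H]1OC2=CC(OCC)C(C(C)=O)=CC2[C@H]1O[Si](C(C)C)(C(C)C)C(C)C | intermediate
11 | 1-[(2R,3R)-2-[(4R)-2,2-dimethyl-1,3-dioxolan-4-yl]-3-[(triisopropylsilyl)oxy]-2,3-dihydro-1-benzofuran-5-yl]ethan-1-one | CC1(C)OC[C@@H](O1)[C@H]1Oc2ccc(C(C)=O)cc2[C@H]1O[Si](C(C)C)(C(C)C)C(C)C | intermediate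
12 | (1S)-1-[(2R,3R)-2-[(4R)-2,2-dimethyl-1,3-dioxolan-4-yl]-3-[(triisopropylsilyl)oxy]-2,3-dihydro-1-benzofuran-5-yl]ethan-1-ol | CC1(C)OC[C@@H](O1)[C@H]1Oc2ccc([C@H](C)O)cc2[C@H]1O[Si](C(C)C)(C(C)C)C(C)C | intermediate
13 | (1S)-1-[(2R,3R)-2-[(4R)-2,2-dimethyl-1,3-dioxolan-4-yl]-3-[(triisopropylsilyl)oxy]-2,3-dihydro-1-benzofuran-5-yl]ethyl 3-methylbut-2-enoate | CC1(C)OC[C@@H](O1)[C@H]1Oc2ccc([C@H](C)OC(=O)C=C(C)C)cc2[C@H]1O[Si](C(C)C)(C(C)C)C(C)C | intermediate
14 | (1S)-1-[(2R,3R)-2-[(1R)-1,2-dihydroxyethyl]-3-[(triisopropylsilyl)oxy]-2,3-dihydro-1-benzofuran-5-yl]ethyl 3-methylbut-2-enoate | OC[C@@H](O)[C@H]1Oc2ccc([C@H](C)OC(=O)C=C(C)C)cc2[C@H]1O[Si](C(C)C)(C(C)C)C(C)C | intermediate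
15 | stannylene acetal of 14: the 2,2-dibutyl-1,3,2-dioxastannolane formed from its two side-chain hydroxyls (all stereocentres as in 14) | CCCC[Sn]1(CCCC)OC[C@@H](O1)[C@H]1Oc2ccc([C@H](C)OC(=O)C=C(C)C)cc2[C@H]1O[Si](C(C)C)(C(C)C)C(C)C | intermediate
16 | (1S)-1-[(2R,3R)-2-[(1R)-1-hydroxy-2-[(4-methoxybenzyl)oxy]ethyl]-3-[(triisopropylsilyl)oxy]-2,3-dihydro-1-benzofuran-5-yl]ethyl 3-methylbut-2-enoate | COc1ccc(COC[C@@H](O)[C@H]2Oc3ccc([C@H](C)OC(=O)C=C(C)C)cc3[C@H]2O[Si](C(C)C)(C(C)C)C(C)C)cc1 | intermediate
17 | (1S)-1-[(2S,3R)-2-{[(4-methoxybenzyl)oxy]acetyl}-3-[(triisopropylsilyl)oxy]-2,3-dihydro-1-benzofuran-5-yl]ethyl 3-methylbut-2-enoate (cis) | COc1ccc(COCC(=O)[C@H]2Oc3ccc([C@H](C)OC(=O)C=C(C)C)cc3[C@H]2O[Si](C(C)C)(C(C)C)C(C)C)cc1 | intermediate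
18 | (1S)-1-[(2R,3R)-2-{3-[(4-methoxybenzyl)oxy]prop-1-en-2-yl}-3-[(triisopropylsilyl)oxy]-2,3-dihydro-1-benzofuran-5-yl]ethyl 3-methylbut-2-enoate | C=C(COCc1ccc(OC)cc1)[C@H]1Oc2ccc([C@H](C)OC(=O)C=C(C)C)cc2[C@H]1O[Si](C(C)C)(C(C)C)C(C)C | intermediate
19 | (1S)-1-[(2R,3R)-3-hydroxy-2-{3-[(4-methoxybenzyl)oxy]prop-1-en-2-yl}-2,3-dihydro-1-benzofuran-5-yl]ethyl 3-methylbut-2-enoate | C=C(COCc1ccc(OC)cc1)[C@H]1Oc2ccc([C@H](C)OC(=O)C=C(C)C)cc2[C@H]1O | intermediate
20 | (2R,3R)-2-{3-[(4-methoxybenzyl)oxy]prop-1-en-2-yl}-5-[(1S)-1-[(3-methylbut-2-enoyl)oxy]ethyl]-2,3-dihydro-1-benzofuran-3-yl 3-methylbutanoate | C=C(COCc1ccc(OC)cc1)[C@H]1Oc2ccc([C@H](C)OC(=O)C=C(C)C)cc2[C@H]1OC(=O)CC(C)C | intermediate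
21 | (2R,3R)-2-(3-hydroxyprop-1-en-2-yl)-5-[(1S)-1-[(3-methylbut-2-enoyl)oxy]ethyl]-2,3-dihydro-1-benzofuran-3-yl 3-methylbutanoate | C=C(CO)[C@H]1Oc2ccc([C@H](C)OC(=O)C=C(C)C)cc2[C@H]1OC(=O)CC(C)C | intermediate
22 | (2R,3R)-5-[(1S)-1-[(3-methylbut-2-enoyl)oxy]ethyl]-2-(3-oxoprop-1-en-2-yl)-2,3-dihydro-1-benzofuran-3-yl 3-methylbutanoate | C=C(C=O)[C@H]1Oc2ccc([C@H](C)OC(=O)C=C(C)C)cc2[C@H]1OC(=O)CC(C)C | target

## Step count and uncertain steps

Total: 16 steps. Longest linear sequence: 16 steps, from 1 to 22; 7 and 9 are bought.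

**Step 6 (key step).** The cycloaddition of a furanoid C1-(alkoxyvinyl) glycal carrying an allylic C3 ether has not been tried. The most likely failures are decomposition of the dienol ether before it cycloadds (hydrolysis, or loss of silanol with furan formation on warming or with trace acid) and oligomerisation of the ynone by conjugate addition. The fallback sets out from 8 and uses the more tractable alkene dienophile but-3-en-2-one at lower temperature, which should give 1-[(2R,3R)-2-[(4R)-2,2-dimethyl-1,3-dioxolan-4-yl]-6-ethoxy-3-[(triisopropylsilyl)oxy]-2,3,3a,4,5,6-hexahydro-1-benzofuran-5-yl]ethan-1-one F1. DBU would expel ethanol from this β-ethoxy ketone to give the dienone 1-[(2R,3R)-2-[(4R)-2,2-dimethyl-1,3-dioxolan-4-yl]-3-[(triisopropylsilyl)oxy]-2,3,3a,4-tetrahydro-1-benzofuran-5-yl]ethan-1-one F2, and DDQ dehydrogenation of F2 returns to the route at 11. The silyl ether at C3, unlike a PMB ether, allows this oxidant.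

**Step 4.** Lithiation may stray to other sites, and the α-iodo enol ether may not survive the oxidising quench and work-up. The fallback sets out from 4: the lithio species is trapped with Bu3SnCl to give the storable 1,4-anhydro-2-deoxy-5,6-O-isopropylidene-1-(tributylstannyl)-3-O-triisopropylsilyl-D-arabino-hex-1-enitol F3, and iododestannylation (I2, CH2Cl2, 0 °C) just before the coupling returns to the route at 6.

**Step 5.** Protodehalogenation or hydrolysis of the iodide and protodeboronation of the β-alkoxyvinyl boronate in warm aqueous base can outrun the coupling, and the dienol ether may hydrolyse on isolation. The fallback sets out from 4 and avoids the halide. Lithiation as in step 4 and a DMF quench would give 1,4-anhydro-2-deoxy-1-C-formyl-5,6-O-isopropylidene-3-O-triisopropylsilyl-D-arabino-hex-1-enitol F4. Wittig reaction with the ylide from (ethoxymethyl)triphenylphosphonium chloride and KHMDS returns to the route at 8. It would come mixed with its geometric isomer 1,4-anhydro-2-deoxy-1-C-[(Z)-2-ethoxyethenyl]-5,6-O-isopropylidene-3-O-triisopropylsilyl-D-arabino-hex-1-enitol F5, which reaches the s-cis conformer poorly and would be left behind in step 6.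

**Step 12 (with the ketone from step 11).** Enolisation of the α-aryloxy ketone would epimerise C2 or expel the C3 silyloxy group with aromatisation to a 2-acylbenzofuran; the Lewis-acidic reagent could also ionise the benzylic ester. The fallback sets out from 17: Me3SiCH2MgCl/CeCl3 (THF, −78 °C) should add to the ketone without enolising it and without touching the esters, giving the β-hydroxysilane (1S)-1-[(3R)-2-[2-hydroxy-1-[(4-methoxybenzyl)oxy]-3-(trimethylsilyl)propan-2-yl]-3-[(triisopropylsilyl)oxy]-2,3-dihydro-1-benzofuran-5-yl]ethyl 3-methylbut-2-enoate F6. Peterson elimination (KHMDS, THF, −78 → 0 °C) returns to the route at 18.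

**Step 9.** Acid may ionise the p-alkoxybenzylic senecioate, with solvolysis or loss of configuration at the carbinol carbon, before the acetonide is gone. The fallback sets out from 11, where the ring is deactivated and no benzylic leaving group exists. Aqueous acetic acid would give the diol 1-[(2R,3R)-2-[(1R)-1,2-dihydroxyethyl]-3-[(triisopropylsilyl)oxy]-2,3-dihydro-1-benzofuran-5-yl]ethan-1-one F7. Bu2SnO converts it into its dibutylstannylene acetal F8, and PMBCl gives 1-[(2R,3R)-2-[(1R)-1-hydroxy-2-[(4-methoxybenzyl)oxy]ethyl]-3-[(triisopropylsilyl)oxy]-2,3-dihydro-1-benzofuran-5-yl]ethan-1-one F9. Transfer hydrogenation with RuCl(p-cymene)[(S,S)-TsDPEN] gives the diol (1S)-1-[(2R,3R)-2-[(1R)-1-hydroxy-2-[(4-methoxybenzyl)oxy]ethyl]-3-[(triisopropylsilyl)oxy]-2,3-dihydro-1-benzofuran-5-yl]ethan-1-ol F10. Steglich acylation with one equivalent of 3-methylbut-2-enoic acid at the less hindered benzylic hydroxyl returns to the route at 16.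

## Further compounds

F1 | step 6 | 1-[(2R,3R)-2-[(4R)-2,2-dimethyl-1,3-dioxolan-4-yl]-6-ethoxy-3-[(triisopropylsilyl)oxy]-2,3,3a,4,5,6-hexahydro-1-benzofuran-5-yl]ethan-1-one (C3a, C5 and C6 as formed) | CC1(C)OC[C@@H](O1)[C@H]1OC2=CC(OCC)C(C(C)=O)CC2[C@H]1O[Si](C(C)C)(C(C)C)C(C)C
F2 | step 6 | 1-[(2R,3R)-2-[(4R)-2,2-dimethyl-1,3-dioxolan-4-yl]-3-[(triisopropylsilyl)oxy]-2,3,3a,4-tetrahydro-1-benzofuran-5-yl]ethan-1-one (C3a as formed) | CC1(C)OC[C@@H](O1)[C@H]1OC2=CC=C(C(C)=O)CC2[C@H]1O[Si](C(C)C)(C(C)C)C(C)C
F3 | step 4 | 1,4-anhydro-2-deoxy-5,6-O-isopropylidene-1-(tributylstannyl)-3-O-triisopropylsilyl-D-arabino-hex-1-enitol | CC1(C)OC[C@@H](O1)[C@H]1OC([Sn](CCCC)(CCCC)CCCC)=C[C@H]1O[Si](C(C)C)(C(C)C)C(C)C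
F4 | step 5 | 1,4-anhydro-2-deoxy-1-C-formyl-5,6-O-isopropylidene-3-O-triisopropylsilyl-D-arabino-hex-1-enitol | CC1(C)OC[C@@H](O1)[C@H]1OC(C=O)=C[C@H]1O[Si](C(C)C)(C(C)C)C(C)C
F5 | step 5 | 1,4-anhydro-2-deoxy-1-C-[(Z)-2-ethoxyethenyl]-5,6-O-isopropylidene-3-O-triisopropylsilyl-D-arabino-hex-1-enitol | CC1(C)OC[C@@H](O1)[C@H]1OC(/C=C\OCC)=C[C@H]1O[Si](C(C)C)(C(C)C)C(C)C
F6 | step 12 | (1S)-1-[(3R)-2-[2-hydroxy-1-[(4-methoxybenzyl)oxy]-3-(trimethylsilyl)propan-2-yl]-3-[(triisopropylsilyl)oxy]-2,3-dihydro-1-benzofuran-5-yl]ethyl 3-methylbut-2-enoate (ring substituents cis as in 17; new carbinol centre as formed) | COc1ccc(COCC(O)(C[Si](C)(C)C)[C@H]2Oc3ccc([C@H](C)OC(=O)C=C(C)C)cc3[C@H]2O[Si](C(C)C)(C(C)C)C(C)C)cc1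
F7 | step 9 | 1-[(2R,3R)-2-[(1R)-1,2-dihydroxyethyl]-3-[(triisopropylsilyl)oxy]-2,3-dihydro-1-benzofuran-5-yl]ethan-1-one | OC[C@@H](O)[C@H]1Oc2ccc(C(C)=O)cc2[C@H]1O[Si](C(C)C)(C(C)C)C(C)C
F8 | step 9 | dibutylstannylene acetal of F7 (2,2-dibutyl-1,3,2-dioxastannolane from its two side-chain hydroxyls; stereocentres as in F7) | CCCC[Sn]1(CCCC)OC[C@@H](O1)[C@H]1Oc2ccc(C(C)=O)cc2[C@H]1O[Si](C(C)C)(C(C)C)C(C)C
F9 | step 9 | 1-[(2R,3R)-2-[(1R)-1-hydroxy-2-[(4-methoxybenzyl)oxy]ethyl]-3-[(triisopropylsilyl)oxy]-2,3-dihydro-1-benzofuran-5-yl]ethan-1-one | COc1ccc(COC[C@@H](O)[C@H]2Oc3ccc(C(C)=O)cc3[C@H]2O[Si](C(C)C)(C(C)C)C(C)C)cc1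
F10 | step 9 | (1S)-1-[(2R,3R)-2-[(1R)-1-hydroxy-2-[(4-methoxybenzyl)oxy]ethyl]-3-[(triisopropylsilyl)oxy]-2,3-dihydro-1-benzofuran-5-yl]ethan-1-ol | COc1ccc(COC[C@@H](O)[C@H]2Oc3ccc([C@H](C)O)cc3[C@H]2O[Si](C(C)C)(C(C)C)C(C)C)cc1
A1 | alternative 1 | cis-5-(2-methyl-1,3-dioxolan-2-yl)-2-(prop-1-en-2-yl)-2,3-dihydro-1-benzofuran-3-ol | C=C(C)[C@H]1Oc2ccc(C3(C)OCCO3)cc2[C@H]1O
A2 | alternative 1 | 3-methyl-8-(2-methyl-1,3-dioxolan-2-yl)-4H,6H-1,5-benzodioxocine (eight-membered cyclic aryl enol ether) | CC1=COc2ccc(C3(C)OCCO3)cc2COC1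
A3 | alternative 2 | cis-fused acetyl-substituted 3a,8b-dihydrofuro[3,2-b][1]benzofuran-2(3H)-one (acetyl para to the aryl oxygen) | O=C1C[C@H]2Oc3ccc(C(C)=O)cc3[C@H]2O1
A4 | alternative 2 | (4R,5R)-4-(4-acetylphenoxy)-5-{[(1R,2S,5R)-5-methyl-2-(propan-2-yl)cyclohexyl]oxy}oxolan-2-one (trans) | O=C1C[C@@H](Oc2ccc(C(C)=O)cc2)[C@H](O[C@@H]2C[C@H](C)CC[C@H]2C(C)C)O1
A5 | alternative 3 | cis-5-acetyl-2-(prop-1-en-2-yl)-2,3-dihydro-1-benzofuran-3-yl 3-methylbutanoate | C=C(C)[C@H]1Oc2ccc(C(C)=O)cc2[C@H]1OC(=O)CC(C)C
A6 | alternative 3 | (3R,4R)-6-acetyl-3-hydroxy-2,2-dimethyl-3,4-dihydro-2H-chromen-4-yl 3-methylbutanoate (cis) | CC(=O)c1ccc2OC(C)(C)[C@H](O)[C@H](OC(=O)CC(C)C)c2c1
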